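Slowness is what my colleague and I quarrel over at the board. In Tuesday's run free monomer creeps from 93.4% at 40.0 s to 81.8% at 80.0 s, and we disagree on whether such creeping survives in alder and maple.

| flask | free monomer | pre-initiator | impurity | remark | time |
|---|---|---|---|---|---|
| Tuesday's | 0.0020 M | 11 mol% | 0.18 mM | run made earlier |  |
| Thursday's | 0.0020 M | 17 mol% | 0.18 mM | run made earlier |  |
| alder | 0.0020 M | 7.6 mol% | 0.18 mM |  | 2.0 min |
| maple | 0.0020 M | 7.6 mol% | 0.18 mM |  | 8.0 min |

- Tuesday's (time / s: monomer in chains / %, free monomer / %): 10.0: 1.0, 98.7; 12.0: 0.8, 98.2; 20.0: 1.6, 97.5; 30.0: 4.9, 94.6; 40.0: 7.7, 93.4; 60.0: 12.7, 86.9; 80.0: 17.5, 81.8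
- Thursday's (time / s: monomer in chains / %, free monomer / %): 10.0: 1.9, 99.0; 20.0: 4.7, 94.8; 30.0: 13.5, 87.7; 40.0: 20.2, 81.0; 50.0: 25.2, 74.2; 60.0: 29.6, 69.7; 80.0: 35.0, 64.6

(scatter of a reading: 0.5 percentage points)

- the average divides the monomer in chains by the number of chains begun, living and dead together
- the earlier runs do not show the number of chains; that part of a forecast is a guess

- which of the two ends with the longer chains by the average number of monomer units in a chain (chains begun, living or dead) ("neither" if they lie within 10%) (alder / maple / neither)
- average number of monomer units in a chain (chains begun, living or dead) at the end, alder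
- average number of monomer units in a chain (chains begun, living or dead) at the end, maple

She subtracts. The surplus of pre-initiator over impurity is 0.0400 mM on Tuesday and 0.160 mM on Thursday, and she finds the rates in about that ratio. In alder and maple the pre-initiator, 0.152 mM, stands below the impurity, 0.18 mM, so for her the flask stops early. Her forecast says “Everything is activated and killed within about a minute”, and gives neither, with 0.5 and 0.5.

I bet instead that chains once begun keep growing, though the runs do not show the number of chains. Thursday's free monomer M flattens toward a floor M∞, the level at which it stops falling. Three equally spaced readings put it at 60.4%. With a fixed number of living chains the gap M − M∞ shrinks pseudo-first-order, as exp(−λt), with λ proportional to the living chains. Tuesday's readings give λ = 0.0108 s⁻¹.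

Alder and maple share one recipe, so the unknown number of chains cancels from the ratio of their lengths. Neglecting the induction, and with x = exp(−λ·2.0 min), that ratio is R = 1 + x + x·x + x·x·x. A tiny λ gives R = 4.00. I take Tuesday's λ as the upper limit, since alder holds less pre-initiator; then x = 0.273 and R = 1.37, beyond the margin. My answer is maple.

The flask gives maple: 21.6 for alder and 56.6 for maple, a ratio of 2.62, between my limits.

    free monomer + initiator → living end + monomer in chains (k = 68.0 M⁻¹ s⁻¹)
    free monomer + living end → monomer in chains + living end, rate k2*[living end]*[free monomer] (k = 310 M⁻¹ s⁻¹)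
    monomer in chains + living end → free monomer + living end, rate k3*[living end] as long as [monomer in chains] is above zero (k = 0.380 s⁻¹)
    initiator + impurity → spent initiator (k = 19000 M⁻¹ s⁻¹)
    pre-initiator ⇌ initiator (K = 0.500, k = 0.0880 s⁻¹)

Her equality belongs to late times: alder reaches 70.2 at 20.0 min and maple 71.5 at 80.0 min. Now take Θ, the natural logarithm of the starting gap over the final gap, which at equal time and equal M∞ scales with the living ends. Maple, with 69.3% free monomer and 1.08 × 10⁻⁵ M living end, has Θ = 1.49. Its neighbour with 3.1 × 10⁻⁴ M of impurity keeps 81.0%, so Θ = 0.652. That reckons 4.74 × 10⁻⁶ M of living end, against 4.60 × 10⁻⁶ M simulated. With 19.0% monomer in chains, the reckoned length is 80.0, and the neighbour gives 82.5.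

Readings and results come from a simulation for substances that don't exist; noise was put on by code.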